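## The problem

Target 13 is a 3,4-dihydro-6H-isochromene-6,8(7H)-dione. Carbocyclic ring A (C4a, C5, C6, C7, C8, C8a) is fused along C4a–C8a to dihydropyran ring B (O2, C1, C8a, C4a, C4, C3). The rings share one chromophore: the vinylogous ester O2–C1=C8a–C8=O and the dienone C6(=O)–C5=C4a–C8a=C1.

There are two stereocentres. C3 (R) is a methyl-bearing ether carbon of ring B. C7 (R) is fully substituted and carries a methyl group and the linoleate between the C6 and C8 ketones. C3 can be taken from the chiral pool, but it lies across the bicycle from C7 and cannot steer a reagent to one face of ring A. C7 therefore needs reagent control, and C3 helps only in making the two C7 epimers diastereomers.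

The (9Z,12Z)-diene, with its doubly allylic C11 methylene, excludes hydrogenation, strong base, radical conditions and long contact with oxidants once the ester is present. The tertiary acyloxy diketone is open to retro-Claisen cleavage and ketol shifts under base, and the C1 enol ether adds nucleophiles.

The feature that opens the problem is C7. A carbon with CH3 and an acyloxy group next to the C8 ketone is what an ortho-quinone carbonyl carbon becomes once it has accepted a methyl anion and its oxygen an acyl cation. With a methoxy group on C6, the remaining unsaturation of ring A and the C1 methylene are one hydride and one O-methyl away from the target chromophore.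

## Retrosynthesis

**13 ⇒ 12.** No skeletal bond is cut. The C6 ketone is written as a methyl enol ether and C1 as a methylene, giving dienol ether 12 (C5=C6–OMe, C4a=C8a, C1H2). Forward, this is dehydrogenation of a dienol ether to a linear dienone. It is preferred to carrying the C1=C8a enol ether through the organometallic step, where a vinylogous ester would be exposed to a Grignard reagent. The forward reaction must take hydride from C1 and leave the doubly allylic C11 methylene of the ester alone.

**12 ⇒ 7 + 10 + 9.** The C7–CH3 bond and the O7–acyl bond are cut together. The precursor is the flat, C7-achiral ortho-quinone 7, with methylmagnesium bromide 10 and linoleoyl chloride 9; the metal alkoxide 11 links the two bond formations. This is preferred to a late esterification of a neutral tertiary ketol and to an oxidative dearomatisation that would have to form the C7–O bond with stereocontrol. All three oxygens of ring A are present before the step. The forward reaction must select C7 over C8, carbonyl addition over conjugate addition, and one face of C7, and must acylate a hindered alkoxide.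

**9 ⇒ 8.** The acyl chloride comes from linoleic acid 8 by a standard activation, made fresh so that the diene is not stored in an activated form.

**7 ⇒ 6.** The C8 carbonyl oxygen is removed, leaving guaiacol-type phenol 6 (7-OH, 6-OMe, C8–H). A phenol flanked by two methoxy groups could also be oxidised to an ortho-quinone with loss of methanol, but the oxidant would then choose between two methoxy groups. In 6 the para position C4a is blocked and C8 is the only unsubstituted ortho carbon, so only one quinone can form.

**6 ⇒ 5 ⇒ 4.** The phenol is masked as benzyl ether 5. Ring B is then opened at C1–C8a and C1–O2 (oxa-Pictet–Spengler retron), giving alcohol 4 and a formaldehyde equivalent. Closure occurs para to the methoxy group, the normal outcome for 3,4-dialkoxyphenethyl alcohols. The benzyl group is chosen because it survives the Grignard and Lewis acid steps and leaves by hydrogenolysis before any alkene is present.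

**4 ⇒ 1 + 2.** The C4–C4a bond is cut to aryl bromide 1 (through Grignard reagent 3) and (R)-propylene oxide 2. The epoxide supplies C3 with its configuration; no bond to the stereocentre is made or broken.

## Roads not taken

**Alternative 1:** The cut is the C1–C8a bond together with the C1=C8a enol ether. It leads back to formate A2, (2R)-1-[4-(tert-butyldimethylsilyloxy)-4-methyl-3,5-dioxocyclohex-1-en-1-yl]propan-2-yl formate.

- **Forward step:** A mild base would form the dienolate spread over C5, C4a and C8a. Its two ends are locally equivalent; the end that attacks the tethered formate carbon becomes C8a. Acid work-up would dehydrate the cyclic hemiacetal to silyl ether A1, (3R,7R)-7-(tert-butyldimethylsilyloxy)-3,7-dimethyl-3,4-dihydro-6H-isochromene-6,8(7H)-dione.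
- **Merits:** C1 arrives at the right oxidation level, so no oxidation is needed near a diene. No ortho-quinone is handled. C7 would be fixed by the stereocentre already present, without a chiral reagent.
- **Weak points:** The two dienolate ends differ only in whether the tether approaches on the side of the C7 methyl or the C7 silyloxy group. C3 must read this across the ring, so the bias is likely small and cannot be tuned. O-formylation and loss of the formate compete. A2 is a 2,2-disubstituted 1,3-dione and can undergo retro-Claisen cleavage. After A1, removal of a tertiary silyl ether between two ketones and esterification add two steps.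
- **Comparison:** This road is better in oxidation-state economy and in avoiding a quinone. The adopted plan sets against it a shorter sequence from commodity materials, the ester formed in the same flask as the stereocentre, and a C7 selectivity that can be changed through the chiral ligand.

**Alternative 2:** The cut is the C4a=C5 double bond, an aldol condensation retron. It leads to triketone A4, (2R)-2-methyl-5-[(2R)-2-methyl-3-oxo-2-(triethylsilyloxy)butanoyl]oxan-4-one.

- **Forward step:** An amine salt or a sulfonic acid would condense the C5 methyl group of the C6 ketone with the C4a carbonyl. This closes ring A to enol A3, (3R,7S)-8-hydroxy-3,7-dimethyl-7-(triethylsilyloxy)-3,4-dihydro-1H-isochromen-6(7H)-one. C7 is arranged as in 13; the descriptor changes because C8 is an enol carbon.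
- **Merits:** Ordinary carbonyl chemistry, a polyketide-like logic, and no stereochemical decision in the ring closure.
- **Weak points:** The C7 problem is only moved into A4. Its quaternary carbinol carbon is chiral through the difference between an acetyl and an acyl arm, and is no easier to make as one enantiomer. A4 is a non-enolisable 2-oxy-1,3-diketone and is prone to retro-Claisen cleavage. A second six-membered aldol mode (C4 onto the C6 carbonyl) competes. A3 is still two hydrogens short at C1 and silylated, so oxidation, desilylation and acylation follow.
- **Comparison:** Only the robustness of the ring-closing reaction type is better than in the adopted plan. The route is longer and does not avoid the late oxidation at C1.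

**Alternative 3:** The cut is the C7–C8 bond, a crossed benzoin retron. It leads to aldehyde A6, (2R)-4-[(Z)-2,3-dioxobutylidene]-2-methyl-3,4-dihydro-2H-pyran-5-carbaldehyde.

- **Forward step:** A chiral triazolium-derived carbene with an amine base would turn the C8 aldehyde into an acyl anion equivalent. This adds to the C7 ketone and closes six-membered ring A to alcohol A5, (3R,7R)-7-hydroxy-3,7-dimethyl-3,4-dihydro-6H-isochromene-6,8(7H)-dione.
- **Merits:** Catalytic enantiocontrol at C7 by a reaction class with strong precedent for aldehyde–ketone ring closures. A5 is already at the oxidation level of 13 and one acylation away. In precedent for stereocontrol this road is better than the adopted plan.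
- **Weak points:** The C8 aldehyde is a vinylogous formate (O2–C1=C8a–CHO), a poor electrophile for the carbene, and may react through C1. The C6 carbonyl offers a five-membered closure. The Z geometry at C4a=C5 must be made and kept. A6 is a polycarbonyl diene that needs many steps and is likely short-lived. The acylation with the costly acid remains a separate step.
- **Comparison:** The adopted plan sets against it four ordinary steps to quinone 7, all ring A oxygens supplied by the arene, and ester formation in the key flask. Its weaker footing at C7 is offset by the separability of the epimers and a fallback in known chemistry.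

Key step: step 6

Assumption: the reagent from (R,R)-TADDOL is taken to deliver methyl to the C7 face that leads to the (7R) ester; should the (7S) epimer prevail, the same procedure is run with (S,S)-TADDOL.

## Route

Step 1
Reactants: 1 1-(benzyloxy)-4-bromo-2-methoxybenzene; 2 (R)-propylene oxide [(2R)-2-methyloxirane]
Product: 4 (2R)-1-[4-(benzyloxy)-3-methoxyphenyl]propan-2-ol, via arylmagnesium bromide 3 (not isolated)
Conditions: Mg, THF, reflux; then CuI (10 mol%), 2, −30 → 0 °C; 1 M HCl
Reagents that add atoms: none
Why: Copper-catalysed opening of a terminal epoxide by an aryl Grignard reagent at the unsubstituted carbon (SN2); the C–O bond at the stereocentre is untouched, so the (R) configuration of 2 becomes C3 of the target.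

Step 2
Reactants: 4 (2R)-1-[4-(benzyloxy)-3-methoxyphenyl]propan-2-ol
Product: 5 (3R)-7-(benzyloxy)-6-methoxy-3-methylisochromane
Conditions: CH2(OMe)2, BF3·OEt2, CH2Cl2, 0 °C → rt
Reagents that add atoms: dimethoxymethane, COCOC
Why: Oxa-Pictet–Spengler cyclisation: the alcohol and the acetal give an oxocarbenium ion that substitutes the ring para to the methoxy group (the ortho site between methoxy and side chain is hindered), forming C1–C8a and closing ring B; C3 is not involved.

Step 3
Reactants: 5 (3R)-7-(benzyloxy)-6-methoxy-3-methylisochromane
Product: 6 (3R)-6-methoxy-3-methylisochroman-7-ol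
Conditions: H2 (1 atm), 10% Pd/C, EtOAc, rt
Reagents that add atoms: none
Why: Hydrogenolysis of the benzyl aryl ether; the cyclic benzylic C1–O2 ether is cleaved far more slowly at 1 atm and room temperature, and no alkene is yet present.

Step 4
Reactants: 6 (3R)-6-methoxy-3-methylisochroman-7-ol
Product: 7 (3R)-6-methoxy-3-methyl-3,4-dihydro-1H-isochromene-7,8-dione
Conditions: (KSO3)2NO (2.5 equiv), aq KH2PO4, acetone–H2O, 0 °C; extraction into CH2Cl2, used at once
Reagents that add atoms: dipotassium nitrosodisulfonate (KSO3)2NO, [K+].[K+].[O]N(S(=O)(=O)[O-])S(=O)(=O)[O-]
Why: Teuber oxidation: the phenoxyl radical formed by the first equivalent couples with a second at C8, the only unsubstituted ortho carbon (para C4a is blocked), and loss of imidodisulfonate gives the ortho-quinone with the 6-methoxy group retained, as known for 4-alkyl-2-methoxyphenols.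

Step 5
Reactants: 8 linoleic acid [(9Z,12Z)-octadeca-9,12-dienoic acid]
Product: 9 linoleoyl chloride [(9Z,12Z)-octadeca-9,12-dienoyl chloride]
Conditions: (COCl)2, DMF (cat.), CH2Cl2, 0 °C → rt; concentrated under argon, used crude
Reagents that add atoms: oxalyl chloride, O=C(Cl)C(=O)Cl
Why: Acid chloride formation under Vilsmeier catalysis at or below room temperature, conditions that leave the skipped Z,Z-diene untouched.

Step 6
Reactants: 7 (3R)-6-methoxy-3-methyl-3,4-dihydro-1H-isochromene-7,8-dione; 10 methylmagnesium bromide; 9 linoleoyl chloride
Product: 12 (3R,7R)-6-methoxy-3,7-dimethyl-8-oxo-3,4,7,8-tetrahydro-1H-isochromen-7-yl (9Z,12Z)-octadeca-9,12-dienoate, via bromomagnesium C7-alkoxide 11 (not isolated)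
Conditions: (R,R)-TADDOL (1.1 equiv), 10 (3.3 equiv), THF, 0 °C then −100 °C; 7, −100 °C; then 9 (1.5 equiv), DMAP (10 mol%), −78 → 0 °C; pH 7 phosphate buffer
Reagents that add atoms: none
Why: Proposed new method: the bis(bromomagnesium) alkoxide TADDOL(OMgBr)2, formed from (R,R)-TADDOL [(4R,5R)-2,2-dimethyl-α,α,α′,α′-tetraphenyl-1,3-dioxolane-4,5-dimethanol] and two equivalents of 10, takes up a third equivalent of 10 and binds quinone 7 through O7 and O8 as a five-membered chelate, methyl is transferred inside this chiral aggregate to C7 to give alkoxide 11, and 11 is acylated on oxygen by 9 (through its acylpyridinium ion) before any proton source is added. The closest known reaction types are the 1,2-addition of methyllithium or methyl Grignard reagents to ortho-quinones giving 6-hydroxy-6-methylcyclohexa-2,4-dienones, the TADDOL-assisted enantioselective addition of Grignard reagents to ketones, and the O-acylation of magnesium alkoxides by acid chlorides; their combination on a chelating ortho-quinone with face control has not been shown. No ring closes. The new stereocentre C7 is set by the chiral magnesium TADDOLate (reagent control), because C3 lies on ring B too far away to bias the faces of the planar quinone; C3 makes the two C7 epimers diastereomers, so a minor epimer can be removed by chromatography. Site selectivity for C7 over C8 comes from the substrate: C8 is the carbonyl of a doubly vinylogous ester (O=C8–C8a=C4a–C5=C6–OMe) and is deactivated, whereas C7 only has the methoxy group on its alpha carbon. Carbonyl addition is favoured over conjugate attack at C5, C4a or C6 by the hard, chelate-delivered methyl group, and over electron transfer or deprotonation at C1 and C4 by the low temperature and the alkoxide-bound reagent.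

Step 7
Reactants: 12 (3R,7R)-6-methoxy-3,7-dimethyl-8-oxo-3,4,7,8-tetrahydro-1H-isochromen-7-yl (9Z,12Z)-octadeca-9,12-dienoate
Product: 13 (3R,7R)-3,7-dimethyl-6,8-dioxo-4,6,7,8-tetrahydro-3H-isochromen-7-yl (9Z,12Z)-octadeca-9,12-dienoate
Conditions: DDQ (1.2 equiv), acetone–H2O (20:1), 0 °C, dark, argon; aq NaHCO3
Reagents that add atoms: water, O
Why: DDQ dehydrogenation of a dienol ether, the reaction type that converts steroidal 3-alkoxy-3,5-dienes into 4,6-dien-3-ones: hydride leaves C1, which is allylic to the terminus of the C8a=C4a–C5=C6(OMe) dienol ether and alpha to O2, and water hydrolyses the C6 methoxy-oxocarbenium ion to the ketone, leaving C1=C8a and C4a=C5; C3 and the quaternary C7 are not touched.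

## Compound list

1 | 1-(benzyloxy)-4-bromo-2-methoxybenzene | COc1cc(Br)ccc1OCc1ccccc1 | starting material
2 | (R)-propylene oxide, (2R)-2-methyloxirane | C[C@@H]1CO1 | starting material
3 | [4-(benzyloxy)-3-methoxyphenyl]magnesium bromide | COc1cc([Mg]Br)ccc1OCc1ccccc1 | intermediate
4 | (2R)-1-[4-(benzyloxy)-3-methoxyphenyl]propan-2-ol | C[C@@H](O)Cc1ccc(OCc2ccccc2)c(OC)c1 | intermediate
5 | (3R)-7-(benzyloxy)-6-methoxy-3-methylisochromane | C[C@@H]1Cc2cc(OC)c(OCc3ccccc3)cc2CO1 | intermediate
6 | (3R)-6-methoxy-3-methylisochroman-7-ol | C[C@@H]1Cc2cc(OC)c(O)cc2CO1 | intermediate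
7 | (3R)-6-methoxy-3-methyl-3,4-dihydro-1H-isochromene-7,8-dione | COC1=CC2=C(CO[C@H](C)C2)C(=O)C1=O | intermediate
8 | linoleic acid, (9Z,12Z)-octadeca-9,12-dienoic acid | CCCCC/C=C\C/C=C\CCCCCCCC(=O)O | starting material
9 | linoleoyl chloride, (9Z,12Z)-octadeca-9,12-dienoyl chloride | CCCCC/C=C\C/C=C\CCCCCCCC(=O)Cl | intermediate
10 | methylmagnesium bromide | C[Mg]Br | starting material
11 | bromomagnesium (3R,7R)-6-methoxy-3,7-dimethyl-8-oxo-3,4,7,8-tetrahydro-1H-isochromen-7-olate | Br[Mg]O[C@]1(C)C(OC)=CC2=C(CO[C@H](C)C2)C1=O | intermediate
12 | (3R,7R)-6-methoxy-3,7-dimethyl-8-oxo-3,4,7,8-tetrahydro-1H-isochromen-7-yl (9Z,12Z)-octadeca-9,12-dienoate | CCCCC/C=C\C/C=C\CCCCCCCC(=O)O[C@]1(C)C(OC)=CC2=C(CO[C@H](C)C2)C1=O | intermediate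
13 | (3R,7R)-3,7-dimethyl-6,8-dioxo-4,6,7,8-tetrahydro-3H-isochromen-7-yl (9Z,12Z)-octadeca-9,12-dienoate | CCCCC/C=C\C/C=C\CCCCCCCC(=O)O[C@]1(C)C(=O)C=C2C[C@@H](C)OC=C2C1=O | target

## Step count and least certain steps

Total step count: 7. Longest linear sequence: 6 steps (steps 1, 2, 3, 4, 6, 7 from bromide 1); the acyl branch contributes step 5.

**Step 6 (key step, proposed new method).**
- **What may go wrong:** Poor facial selectivity at C7 is the most likely failure, because the induction of a magnesium TADDOLate has not been tested on a chelating ortho-quinone and the substrate offers no bias. Electron transfer from the Grignard reagent to the quinone, deprotonation at C1 or C4 with tautomerisation of the quinone, and incomplete acylation of the hindered alkoxide may lower the yield further.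
- **Fallback (known chemistry), from 7 back to 12:** Quinone 7 is treated with MeCeCl2, made from 10 and anhydrous CeCl3 in THF at −78 °C, and quenched with aqueous NH4Cl. This should give the ketol as both C7 epimers, (3R,7RS)-7-hydroxy-6-methoxy-3,7-dimethyl-3,4-dihydro-1H-isochromen-8(7H)-one F1. The epimers are separated by preparative HPLC to give (3R,7R)-7-hydroxy-6-methoxy-3,7-dimethyl-3,4-dihydro-1H-isochromen-8(7H)-one F2. F2 is esterified with 9 (Et3N, DMAP, CH2Cl2, 0 °C) and rejoins the route at 12. Half of the material is given up with the unwanted epimer.

**Step 4.**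
- **What may go wrong:** Oxidative loss of the C6 methoxy group in competition with oxygenation of C8–H, and tautomerisation or self-condensation of the electron-rich ortho-quinone during aqueous isolation.
- **Fallback, from 6 back to 7:** Casnati–Skattebøl ortho-formylation of phenol 6 (MgCl2, Et3N, paraformaldehyde, MeCN, reflux) should occur at the only free ortho carbon and give (3R)-7-hydroxy-6-methoxy-3-methylisochromane-8-carbaldehyde F3. Dakin oxidation (H2O2, aq NaOH) should give the catechol (3R)-6-methoxy-3-methylisochromane-7,8-diol F4. Ag2O in dry Et2O over Na2SO4 oxidises F4 under neutral, water-free conditions to 7, which is filtered straight into the key step.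

**Step 7.**
- **What may go wrong:** Hydride or hydrogen-atom abstraction at the doubly allylic C11 methylene of the linoleate, leading to conjugation or oxidation of the diene, may compete with abstraction at C1. C1 is slowed by the C8 ketone on C8a.
- **Fallback, from 11 back to 13:** The order of events is changed. Alkoxide 11 is quenched with aqueous NH4Cl in place of 9 to give ketol F2, (3R,7R)-7-hydroxy-6-methoxy-3,7-dimethyl-3,4-dihydro-1H-isochromen-8(7H)-one F2. DDQ in wet acetone should convert it to (3R,7R)-7-hydroxy-3,7-dimethyl-3,4-dihydro-6H-isochromene-6,8(7H)-dione F5 with no diene present. The tertiary hydroxyl of F5 is then acylated with 9 (Et3N, DMAP, CH2Cl2) to give 13.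

**Step 2.**
- **What may go wrong:** Intermolecular Friedel–Crafts alkylation to diarylmethanes, or Lewis acid cleavage of the benzyl ether, in place of ring closure.
- **Fallback, from 4 back to 5:** Bromination of 4 with NBS in MeCN para to the methoxy group should give (2R)-1-[4-(benzyloxy)-2-bromo-5-methoxyphenyl]propan-2-ol F6. Treatment with n-BuLi (2.2 equiv, THF, −78 °C) and then DMF gives the hydroxy aldehyde, which closes to the lactol (3R)-7-(benzyloxy)-6-methoxy-3-methylisochroman-1-ol F7. Ionic hydrogenation (Et3SiH, CF3CO2H, CH2Cl2) reduces F7 to 5.

## Further compounds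

F1 | step 6 | (3R,7RS)-7-hydroxy-6-methoxy-3,7-dimethyl-3,4-dihydro-1H-isochromen-8(7H)-one (both C7 epimers) | OC1(C)C(OC)=CC2=C(CO[C@H](C)C2)C1=O
F2 | step 6 | (3R,7R)-7-hydroxy-6-methoxy-3,7-dimethyl-3,4-dihydro-1H-isochromen-8(7H)-one | O[C@]1(C)C(OC)=CC2=C(CO[C@H](C)C2)C1=O
F3 | step 4 | (3R)-7-hydroxy-6-methoxy-3-methylisochromane-8-carbaldehyde | C[C@@H]1Cc2cc(OC)c(O)c(C=O)c2CO1
F4 | step 4 | (3R)-6-methoxy-3-methylisochromane-7,8-diol | C[C@@H]1Cc2cc(OC)c(O)c(O)c2CO1
F5 | step 7 | (3R,7R)-7-hydroxy-3,7-dimethyl-3,4-dihydro-6H-isochromene-6,8(7H)-dione | O[C@]1(C)C(=O)C=C2C[C@@H](C)OC=C2C1=O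
F6 | step 2 | (2R)-1-[4-(benzyloxy)-2-bromo-5-methoxyphenyl]propan-2-ol | C[C@@H](O)Cc1cc(OC)c(OCc2ccccc2)cc1Br
F7 | step 2 | (3R)-7-(benzyloxy)-6-methoxy-3-methylisochroman-1-ol | C[C@@H]1Cc2cc(OC)c(OCc3ccccc3)cc2C(O)O1
A1 | alternative 1 | (3R,7R)-7-(tert-butyldimethylsilyloxy)-3,7-dimethyl-3,4-dihydro-6H-isochromene-6,8(7H)-dione | CC(C)(C)[Si](C)(C)O[C@]1(C)C(=O)C=C2C[C@@H](C)OC=C2C1=O
A2 | alternative 1 | (2R)-1-[4-(tert-butyldimethylsilyloxy)-4-methyl-3,5-dioxocyclohex-1-en-1-yl]propan-2-yl formate | O=CO[C@H](C)CC1=CC(=O)C(C)(O[Si](C)(C)C(C)(C)C)C(=O)C1
A3 | alternative 2 | (3R,7S)-8-hydroxy-3,7-dimethyl-7-(triethylsilyloxy)-3,4-dihydro-1H-isochromen-6(7H)-one | CC[Si](CC)(CC)O[C@]1(C)C(=O)C=C2C[C@@H](C)OCC2=C1O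
A4 | alternative 2 | (2R)-2-methyl-5-[(2R)-2-methyl-3-oxo-2-(triethylsilyloxy)butanoyl]oxan-4-one | CC[Si](CC)(CC)O[C@](C)(C(C)=O)C(=O)C1CO[C@H](C)CC1=O
A5 | alternative 3 | (3R,7R)-7-hydroxy-3,7-dimethyl-3,4-dihydro-6H-isochromene-6,8(7H)-dione | O[C@]1(C)C(=O)C=C2C[C@@H](C)OC=C2C1=O
A6 | alternative 3 | (2R)-4-[(Z)-2,3-dioxobutylidene]-2-methyl-3,4-dihydro-2H-pyran-5-carbaldehyde | CC(=O)C(=O)/C=C1/C[C@@H](C)OC=C1C=O
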